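**Retrosynthetic overview**

1. The target 15 is the (3S)-isoflavanone; it comes from its tris-MOM ether 14 by acetal cleavage.
2. Key disconnection C3–C4 of ring C: 14 from the open-chain bis-chloride 13 (aroyl chloride on ring A, racemic benzylic chloride at C3) by a nickel-catalysed enantioconvergent reductive ring closure that makes ring C and the only stereocentre together.
3. Enabling feature: C3 is benzylic to ring B and para to its pyran oxygen (stabilized radical), C4 is the acyl carbon on C4a of ring A, and the C8a–O1–C2 ether holds C3 and C4 in a 1,6 relation.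
4. 13 comes from phenol 10 (ring A, from 2,4,6-trihydroxybenzaldehyde) and aryl oxirane 8 (ring B with its pyran ring) by O1–C2 ether formation, aldehyde oxidation and double chlorination.
5. Ring order: rings A and B are bought as benzene rings; the dimethylpyran ring on ring B is formed first (propargyl ether Claisen/oxa-6π), ring C last.

Key step: step 9

Assumption: the given structure is read as (3S); the sense of induction of the bis(oxazoline) ligand in a ring closure is not known, so the ligand enantiomer that delivers 14 is to be chosen by a test run.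

**Route**

Step 1
Reactants: 1 3,4-dihydroxybenzaldehyde; 2 3-chloro-3-methylbut-1-yne
Product: 3 3-hydroxy-4-[(2-methylbut-3-yn-2-yl)oxy]benzaldehyde
Conditions: K2CO3 (1.05 equiv), KI (10 mol %), CuI (5 mol %), DMF, 25 → 50 °C
Reagents that add atoms: none
Why: The 4-OH, para to the formyl group, is the more acidic phenol, so one equivalent of base should give only its phenoxide, which is alkylated by the tertiary propargylic chloride (copper-assisted Williamson-type propargylic etherification).

Step 2
Reactants: 3 3-hydroxy-4-[(2-methylbut-3-yn-2-yl)oxy]benzaldehyde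
Product: 6 8-hydroxy-2,2-dimethyl-2H-chromene-6-carbaldehyde, via allenyl catechol 4 (not isolated), via ortho-quinone methide 5 (not isolated)
Conditions: o-xylene, 140 °C
Reagents that add atoms: none
Why: Aryl propargyl ether Claisen rearrangement, 1,5-hydrogen shift and oxa-6π electrocyclization; C5 is the only free ortho position of the ether, so the pyran ring can close only there.

Step 3
Reactants: 6 8-hydroxy-2,2-dimethyl-2H-chromene-6-carbaldehyde
Product: 7 8-(methoxymethoxy)-2,2-dimethyl-2H-chromene-6-carbaldehyde
Conditions: MOMCl, i-Pr2NEt, CH2Cl2, 0 °C → rt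
Reagents that add atoms: chloromethyl methyl ether (MOMCl), COCCl
Why: O-alkylation of the phenol as its acetal (MOM protection) under amine base, to which aldehyde and chromene are inert.

Step 4
Reactants: 7 8-(methoxymethoxy)-2,2-dimethyl-2H-chromene-6-carbaldehyde
Product: 8 2-[8-(methoxymethoxy)-2,2-dimethyl-2H-chromen-6-yl]oxirane (racemic)
Conditions: Me3S+ I−, NaH, DMSO/THF, 0 °C → rt
Reagents that add atoms: trimethylsulfonium iodide, C[S+](C)C.[I-]
Why: Corey–Chaykovsky epoxidation of an aryl aldehyde by the sulfonium ylide; the stereocentre forms as a racemate, which is harmless because it is erased at the radical stage of step 9.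

Step 5
Reactants: 9 2,4,6-trihydroxybenzaldehyde
Product: 10 2-hydroxy-4,6-bis(methoxymethoxy)benzaldehyde
Conditions: MOMCl (2.2 equiv), i-Pr2NEt, CH2Cl2, 0 °C → rt
Reagents that add atoms: chloromethyl methyl ether (MOMCl), COCCl
Why: MOM protection of the 4-OH and one ortho OH; the last ortho OH is hydrogen-bonded to the formyl group and should stay free (selective acetalization of a chelated phenol).

Step 6
Reactants: 10 2-hydroxy-4,6-bis(methoxymethoxy)benzaldehyde; 8 2-[8-(methoxymethoxy)-2,2-dimethyl-2H-chromen-6-yl]oxirane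
Product: 11 2-{2-hydroxy-2-[8-(methoxymethoxy)-2,2-dimethyl-2H-chromen-6-yl]ethoxy}-4,6-bis(methoxymethoxy)benzaldehyde (racemic)
Conditions: Cs2CO3 (0.3 equiv), DMF, 80 °C
Reagents that add atoms: none
Why: Base-catalysed opening of a terminal epoxide by a phenoxide (SN2 at the unhindered CH2), which forms the O1–C2 ether; the sub-stoichiometric base leaves unreacted phenol to protonate the product alkoxide.

Step 7
Reactants: 11 2-{2-hydroxy-2-[8-(methoxymethoxy)-2,2-dimethyl-2H-chromen-6-yl]ethoxy}-4,6-bis(methoxymethoxy)benzaldehyde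
Product: 12 2-{2-hydroxy-2-[8-(methoxymethoxy)-2,2-dimethyl-2H-chromen-6-yl]ethoxy}-4,6-bis(methoxymethoxy)benzoic acid (racemic)
Conditions: NaClO2, NaH2PO4, 2-methylbut-2-ene, t-BuOH/THF/H2O, 0 °C → rt
Reagents that add atoms: sodium chlorite, [Na+].[O-]Cl=O
Why: Pinnick oxidation of the aldehyde; the alkene scavenger removes HOCl before it can attack the chromene or the electron-rich rings, and the secondary alcohol and MOM ethers should survive the buffered medium.

Step 8
Reactants: 12 2-{2-hydroxy-2-[8-(methoxymethoxy)-2,2-dimethyl-2H-chromen-6-yl]ethoxy}-4,6-bis(methoxymethoxy)benzoic acid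
Product: 13 2-{2-chloro-2-[8-(methoxymethoxy)-2,2-dimethyl-2H-chromen-6-yl]ethoxy}-4,6-bis(methoxymethoxy)benzoyl chloride (racemic)
Conditions: 1-chloro-N,N,2-trimethylprop-1-en-1-amine (2.5 equiv), CH2Cl2, 0 °C → rt; evaporation, crude used at once
Reagents that add atoms: 1-chloro-N,N,2-trimethylprop-1-en-1-amine, CC(C)=C(Cl)N(C)C
Why: The α-chloroenamine converts the acid into the acid chloride and the benzylic alcohol into the chloride under neutral, HCl-free conditions (chlorodehydroxylation), so MOM ethers and the chromene should be spared.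

Step 9
Reactants: 13 2-{2-chloro-2-[8-(methoxymethoxy)-2,2-dimethyl-2H-chromen-6-yl]ethoxy}-4,6-bis(methoxymethoxy)benzoyl chloride
Product: 14 (3S)-5,7-bis(methoxymethoxy)-3-[8-(methoxymethoxy)-2,2-dimethyl-2H-chromen-6-yl]-2,3-dihydro-4H-chromen-4-one
Conditions: NiCl2(dme) (10 mol %), Ph-BOX [2,2'-(propane-2,2-diyl)bis(4-phenyl-4,5-dihydro-1,3-oxazole), 22 mol %, whichever enantiomer leads to the (3S) ketone], Mn powder (3 equiv), 2,6-dimethylbenzoic acid (0.75 equiv), 3 Å MS, THF/DMA 7:3, 0.02 M, slow addition of 13, 20 °C
Reagents that add atoms: none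
Why: Proposed new method: zerovalent nickel (NiCl2(dme) reduced by Mn) should insert into the aroyl C–Cl bond of 13, the acylnickel should take up the C3 benzylic radical that nickel-mediated chlorine abstraction releases at the other end of the same molecule, and C–C reductive elimination from the trivalent acyl(benzyl)nickel should form the C3–C4 bond. The closest known reaction type is the intermolecular nickel/bis(oxazoline)-catalysed enantioconvergent reductive coupling of acid chlorides with racemic secondary benzylic chlorides, which gives α-aryl ketones with a tertiary stereocentre under these non-basic conditions; new here are the ring-closing mode and the aroyl chloride. Ring C closes in a 6-exo-trig sense at the acyl carbon, by reductive elimination from a seven-membered nickelacycle. C3 is the only new stereocentre and is under catalyst control: both enantiomers of 13 give the same planar benzylic radical, and the C2-symmetric bis(oxazoline) on nickel decides which face bonds to the acyl group. The step needs this face selectivity and a ring closure faster than loss of the β-aryloxide or a β-hydrogen, decarbonylation and dimerization; the para pyran oxygen of ring B stabilizes the radical, the C8a–O1–C2 tether makes its capture intramolecular, high dilution and 20 °C disfavour dimers and decarbonylation, and the acid additive keeps the medium non-basic so that the new α-aryl ketone does not enolize.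

Step 10
Reactants: 14 (3S)-5,7-bis(methoxymethoxy)-3-[8-(methoxymethoxy)-2,2-dimethyl-2H-chromen-6-yl]-2,3-dihydro-4H-chromen-4-one
Product: 15 (3S)-5,7-dihydroxy-3-(8-hydroxy-2,2-dimethyl-2H-chromen-6-yl)-2,3-dihydro-4H-chromen-4-one
Conditions: HCl (2 M in MeOH), THF, 0 °C → rt
Reagents that add atoms: none
Why: Acid-catalysed acetal exchange with methanol removes the three MOM groups; non-basic conditions at or below room temperature are chosen so that C3 does not enolize and the chromene is not hydrated.

**Compound list**

1 | 3,4-dihydroxybenzaldehyde | O=Cc1ccc(O)c(O)c1 | starting material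
2 | 3-chloro-3-methylbut-1-yne | CC(C)(Cl)C#C | starting material
3 | 3-hydroxy-4-[(2-methylbut-3-yn-2-yl)oxy]benzaldehyde | O=Cc1ccc(OC(C)(C)C#C)c(O)c1 | intermediate
4 | 3,4-dihydroxy-5-(3-methylbuta-1,2-dien-1-yl)benzaldehyde (allenyl catechol, formed in the flask) | O=Cc1cc(O)c(O)c(C=C=C(C)C)c1 | intermediate
5 | 5-hydroxy-3-(3-methylbut-2-en-1-ylidene)-4-oxocyclohexa-1,5-diene-1-carbaldehyde (ortho-quinone methide, formed in the flask) | O=CC1=CC(=CC=C(C)C)C(=O)C(O)=C1 | intermediate
6 | 8-hydroxy-2,2-dimethyl-2H-chromene-6-carbaldehyde | CC1(C)C=Cc2cc(C=O)cc(O)c2O1 | intermediate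
7 | 8-(methoxymethoxy)-2,2-dimethyl-2H-chromene-6-carbaldehyde | CC1(C)C=Cc2cc(C=O)cc(OCOC)c2O1 | intermediate
8 | 2-[8-(methoxymethoxy)-2,2-dimethyl-2H-chromen-6-yl]oxirane (racemic) | CC1(C)C=Cc2cc(C3CO3)cc(OCOC)c2O1 | intermediate
9 | 2,4,6-trihydroxybenzaldehyde | O=Cc1c(O)cc(O)cc1O | starting material
10 | 2-hydroxy-4,6-bis(methoxymethoxy)benzaldehyde | O=Cc1c(O)cc(OCOC)cc1OCOC | intermediate
11 | 2-{2-hydroxy-2-[8-(methoxymethoxy)-2,2-dimethyl-2H-chromen-6-yl]ethoxy}-4,6-bis(methoxymethoxy)benzaldehyde (racemic) | O=Cc1c(OCC(O)c2cc3C=CC(C)(C)Oc3c(OCOC)c2)cc(OCOC)cc1OCOC | intermediate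
12 | 2-{2-hydroxy-2-[8-(methoxymethoxy)-2,2-dimethyl-2H-chromen-6-yl]ethoxy}-4,6-bis(methoxymethoxy)benzoic acid (racemic) | OC(=O)c1c(OCC(O)c2cc3C=CC(C)(C)Oc3c(OCOC)c2)cc(OCOC)cc1OCOC | intermediate
13 | 2-{2-chloro-2-[8-(methoxymethoxy)-2,2-dimethyl-2H-chromen-6-yl]ethoxy}-4,6-bis(methoxymethoxy)benzoyl chloride (racemic) | ClC(=O)c1c(OCC(Cl)c2cc3C=CC(C)(C)Oc3c(OCOC)c2)cc(OCOC)cc1OCOC | intermediate
14 | (3S)-5,7-bis(methoxymethoxy)-3-[8-(methoxymethoxy)-2,2-dimethyl-2H-chromen-6-yl]-2,3-dihydro-4H-chromen-4-one | CC1(C)C=Cc2cc([C@H]3COc4cc(OCOC)cc(OCOC)c4C3=O)cc(OCOC)c2O1 | intermediate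
15 | (3S)-5,7-dihydroxy-3-(8-hydroxy-2,2-dimethyl-2H-chromen-6-yl)-2,3-dihydro-4H-chromen-4-one | CC1(C)C=Cc2cc([C@H]3COc4cc(O)cc(O)c4C3=O)cc(O)c2O1 | target

Total steps: 10. Longest linear sequence: 9 steps (1 to 15 through steps 1–4 and 6–10).

**Steps most likely to fail**

Step 9 (key step). The benzylic nickel species or radical may lose the β-aryloxide or a β-hydrogen before the C–C bond forms. The acylnickel may decarbonylate, two molecules may couple instead of one closing, or the cyclic transition state may discriminate the faces of C3 poorly. The fallback uses known chemistry, sets out from 11 and comes back at 14.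
- Oxidation of the benzylic alcohol of 11 with the triacetoxy periodinane DMP (NaHCO3, CH2Cl2) should give keto aldehyde F1.
- An achiral triazolium-derived carbene (Et3N, THF) should close ring C through the same C3–C4 bond by intramolecular crossed benzoin addition of the aldehyde to the ketone, giving racemic 3-hydroxyisoflavanone F2.
- Dehydration with methyl N-(triethylammoniosulfonyl)carbamate (Burgess reagent, toluene, 60 °C) should give isoflavone F3.
- Transfer hydrogenation with RuCl[(S,S)-TsDPEN](p-cymene) and HCO2H/Et3N should reduce the C2=C3 bond and then the ketone, with dynamic kinetic resolution through the enolizable C3. The expected product, by the usual sense of this catalyst with aryl ketones, is cis-(3S,4S)-isoflavan-4-ol F4.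
- Buffered DMP oxidation of the carbinol should return 14 with C3 untouched.

Step 8. The para-alkoxybenzylic chloride may ionize while it is formed or handled (elimination to the enol ether, hydrolysis). The ortho MOM ether may attack the acid chloride with loss of chloromethane. The fallback separates the two activations, sets out from 12 and comes back at 14.
- Redox condensation of 12 with 2,2'-dipyridyl disulfide and PPh3 (CH2Cl2, rt) should give hydroxy thioester F5, an acyl donor that the MOM ether does not attack and that can be chromatographed.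
- One equivalent of the α-chloroenamine should then give chloro thioester F6, made last and used at once.
- F6 is cyclized under the nickel conditions of step 9 to 14; reductive ketone synthesis from S-2-pyridyl thioesters and alkyl halides is a known nickel reaction.

Step 6. The phenoxide may attack the benzylic instead of the terminal epoxide carbon, and the electron-rich aryl oxirane may rearrange to the arylacetaldehyde before it is opened. The fallback builds the O1–C2 bond by alkylation with an α-chloro ketone, sets out from 7 (with 10) and comes back at 12.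
- Addition of chloromethyllithium to 7 (ICH2Cl, MeLi·LiBr, THF, −78 °C, cold acidic quench) should give chlorohydrin F7.
- DMP oxidation should give α-chloro ketone F8.
- O-alkylation of 10 with F8 (K2CO3, NaI cat., acetone, 50 °C) should give keto aldehyde F1, the compound that also opens the first fallback.
- Chlorite oxidation as in step 7 should give keto acid F9.
- NaBH4 (MeOH/THF, 0 °C) should reduce only the ketone and give 12.

**Further compounds**

F1 | step 9 | 2-{2-[8-(methoxymethoxy)-2,2-dimethyl-2H-chromen-6-yl]-2-oxoethoxy}-4,6-bis(methoxymethoxy)benzaldehyde | O=Cc1c(OCC(=O)c2cc3C=CC(C)(C)Oc3c(OCOC)c2)cc(OCOC)cc1OCOC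
F2 | step 9 | 3-hydroxy-5,7-bis(methoxymethoxy)-3-[8-(methoxymethoxy)-2,2-dimethyl-2H-chromen-6-yl]-2,3-dihydro-4H-chromen-4-one (racemic) | CC1(C)C=Cc2cc(C3(O)COc4cc(OCOC)cc(OCOC)c4C3=O)cc(OCOC)c2O1
F3 | step 9 | 5,7-bis(methoxymethoxy)-3-[8-(methoxymethoxy)-2,2-dimethyl-2H-chromen-6-yl]-4H-chromen-4-one | CC1(C)C=Cc2cc(C3=COc4cc(OCOC)cc(OCOC)c4C3=O)cc(OCOC)c2O1
F4 | step 9 | (3S,4S)-5,7-bis(methoxymethoxy)-3-[8-(methoxymethoxy)-2,2-dimethyl-2H-chromen-6-yl]-3,4-dihydro-2H-chromen-4-ol (cis) | CC1(C)C=Cc2cc([C@H]3COc4cc(OCOC)cc(OCOC)c4[C@H]3O)cc(OCOC)c2O1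
F5 | step 8 | S-(pyridin-2-yl) 2-{2-hydroxy-2-[8-(methoxymethoxy)-2,2-dimethyl-2H-chromen-6-yl]ethoxy}-4,6-bis(methoxymethoxy)benzenecarbothioate (racemic) | O=C(Sc1ccccn1)c1c(OCC(O)c2cc3C=CC(C)(C)Oc3c(OCOC)c2)cc(OCOC)cc1OCOC
F6 | step 8 | S-(pyridin-2-yl) 2-{2-chloro-2-[8-(methoxymethoxy)-2,2-dimethyl-2H-chromen-6-yl]ethoxy}-4,6-bis(methoxymethoxy)benzenecarbothioate (racemic) | O=C(Sc1ccccn1)c1c(OCC(Cl)c2cc3C=CC(C)(C)Oc3c(OCOC)c2)cc(OCOC)cc1OCOC
F7 | step 6 | 2-chloro-1-[8-(methoxymethoxy)-2,2-dimethyl-2H-chromen-6-yl]ethanol (racemic) | CC1(C)C=Cc2cc(C(O)CCl)cc(OCOC)c2O1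
F8 | step 6 | 2-chloro-1-[8-(methoxymethoxy)-2,2-dimethyl-2H-chromen-6-yl]ethanone | CC1(C)C=Cc2cc(C(=O)CCl)cc(OCOC)c2O1
F9 | step 6 | 2-{2-[8-(methoxymethoxy)-2,2-dimethyl-2H-chromen-6-yl]-2-oxoethoxy}-4,6-bis(methoxymethoxy)benzoic acid | OC(=O)c1c(OCC(=O)c2cc3C=CC(C)(C)Oc3c(OCOC)c2)cc(OCOC)cc1OCOC
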